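The constants used here were drawn at random within sensible limits; the run is a simulation.

The closed, stirred vessel holds substrate and free catalyst, and the gas held over them dissolves as coupling partner.

    substrate + free catalyst ⇌ catalyst intermediate A (K1 = 1400 L mol⁻¹, k1 = 8.0 L mol⁻¹ s⁻¹)
    coupling partner + catalyst intermediate A → catalyst intermediate B (k2 = 30 L mol⁻¹ s⁻¹)
    catalyst intermediate B → catalyst intermediate C (k3 = 17 s⁻¹)
    catalyst intermediate C → free catalyst + target (k4 = 18 s⁻¹)
    gas ⇌ coupling partner, rate k5*(csat - [coupling partner]) (k5 = 0.12 s⁻¹, csat = 2.8 mM)
    coupling partner + target → over-reaction product (k6 = 2.0 L mol⁻¹ s⁻¹)

- teal: substrate 49 mM; gas 2.8 mM (held); free catalyst 10 mol%; time 2.5 min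
- green: substrate 49 mM; gas 2.8 mM (held); free catalyst 10 mol%; time 3.0 min

- which of these there is most of at the end, counted by the substrate in it, teal (over-reaction product / catalyst intermediate A / target / substrate)
- which of these there is most of at the end, counted by the substrate in it, green (over-reaction product / catalyst intermediate A / target / substrate)
- amount of the one of these that there is most of at the end, in percent of the substrate charged, teal
- amount of the one of these that there is most of at the end, in percent of the substrate charged, green

Step 6 runs one way and the gas is held, so I expect target to turn into over-reaction product if left long enough. What matters here is how far each flask gets in its time, so I need a rate. Coupling partner must dissolve and then meet catalyst intermediate A. Dissolving gives at most 0.336 mM s⁻¹. I name the crossover amount, the amount of catalyst intermediate A at which step 2 uses partner as readily as transfer renews it, the transfer coefficient over the rate constant of step 2: 4.00 mM. Balancing supply against use, the flow through the cycle is that ceiling times bound catalyst over bound catalyst plus crossover amount.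

In teal the catalyst charge is 4.90 mM, and the equilibrium constant times the starting substrate, 69, is far more than 1. So I first put the whole charge in intermediate A, its resting state, and get 0.185 mM s⁻¹, or 56.6% of the substrate turned over in 2.5 min.

But that flow implies 1.26 mM of partner, which drains intermediate A at 0.0378 s⁻¹, faster than it falls apart, at 0.00571 s⁻¹. So, estimating about 30.2 mM of substrate at mid-run from this first flow, I put teal's bound share nearer 84.8%, or 4.15 mM.

Target also takes partner. The first flow gives an estimate of 13.9 mM of it at mid-run, which adds 0.925 mM to the denominator, and that gives 0.154 mM s⁻¹.

By this estimate teal has 47.1% turned over and 8.48% bound, which leaves 44.5% substrate. I reckon that step 6 takes 8.71%, so my target is 38.3%, less than the substrate. The flow should sag a little further in green, but I keep it: 56.5% turned over, 35.1% substrate, and target 43.9%, more than the substrate.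

The forecast says substrate at 44% in teal and target at 46% in green, on the ground that the “catalyst sits mostly as intermediate A”. It names the same species as I do, and its green figure is higher than mine.

The simulation gives substrate at 44.7% in teal and target at 44.9% in green. Take green with 200 mM of substrate at the same loading. Its 20.0 mM of catalyst stands far above the crossover amount, so the first flow is 0.280 mM s⁻¹. With a bound share of 98.4% and target's toll, I reckon the flow at 0.261 mM s⁻¹, which by this estimate turns over 23.5% of the charge in 3.0 min. That flask ends with target and over-reaction product together at 23.5%.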